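The solid substrate shrinks.

in all of them: solid substrate 0.10 M; enzyme 6.9 µM
- larch: capture agent 0.060 M; run made earlier
- flask: capture agent 0.0300 M; time 15 h

larch run (percent of the solid substrate charged)

| time / min | solid substrate / % | complex / % | trapped intermediate / % | starting material / % | product / % |
|---|---|---|---|---|---|
| 5.00 | 99.1 | 0 | 0.7 | 3.5 | 0 |
| 15.0 | 96.0 | 0 | 0.3 | 4.2 | 0.5 |
| 25.0 | 94.1 | 2.2 | 0.9 | 5.5 | 0 |
| 40.0 | 89.1 | 0 | 1.2 | 10.6 | 1.1 |
| 50.0 | 89.9 | 0 | 1.4 | 12.2 | 0 |
| 80.0 | 81.7 | 0.8 | 0 | 16.3 | 0.3 |
| 90.0 | 81.1 | 1.1 | 0 | 19.0 | 0 |

(standard deviation of a reading: 1 percentage point)

- solid substrate is a solid; its amount is given per volume of the solution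
- at the start none of the solid substrate is in solution
- starting material means what is dissolved; the solid is not counted in it
- no earlier run changes the charge of capture agent; that part of a forecast is a guess

- the species in which most of what was charged as solid substrate, at 15 h sits (complex / starting material / trapped intermediate / product)
- the largest share itself, whichever of these holds it, in percent of the solid substrate charged

In the larch run, paired readings put the solid substrate at 89.5% around 45.0 min and 81.4% around 85.0 min. The rate of dissolving therefore goes from 0.00233 min⁻¹ of the charge between the start and the first pair to 0.00202 min⁻¹ between the two pairs, a factor of 0.868, and with a scatter of 1 percentage point on each reading that factor, and what is read from it below, is loose. Read as a first-order fade as the solution fills, this slowing is 0.00333 min⁻¹, which puts the rate at the start at 0.00252 min⁻¹. Dividing the start rate by the slowing makes time drop out and gives the reach, the share of the charge that the fading rate adds up to: 75.4%. By 15 h the reckoning here has 71.7% dissolved, less than the whole charge, so solid substrate should remain in the flask, and since the readings of the other species in the larch run stay about as small as a few times the scatter, starting material should stand near that figure.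

The forecast says starting material at 70%, a little under this reckoning: “Starting material should still dominate”.

The flask gives starting material at 64.8%, which is 5.2 points below the forecast.

    starting material + enzyme ⇌ complex (K = 13.0 M⁻¹, k = 170 M⁻¹ s⁻¹)
    complex ⇌ enzyme + product (K = 0.210 M, k = 8.20 s⁻¹)
    capture agent + complex → trapped intermediate (k = 6.40 M⁻¹ s⁻¹)
    2 starting material → homo dimer (k = 1.60 × 10⁻⁵ M⁻¹ s⁻¹)
    solid substrate ⇌ starting material, rate k5*(cs5 - [starting material]) while solid is left; crystals form when [starting material] > cs5 (solubility = 0.0690 M, k = 6.20 × 10⁻⁵ s⁻¹)

The flask still holds 30.4% of solid substrate, so 69.6% has dissolved, and homo dimer, each counted as the two starting material it holds, stands at 4.53%. Taken as a concentration, the reach is 0.0754 M, and the same fading rate adds up to 0.0717 M by 15 h, which is 120% of the 0.060 M charged in the neighbouring flask, more than that charge, so on this reckoning its solid substrate should be dissolved by then. At 15.0 h that neighbour holds solid substrate 0%, homo dimer 6.77% and starting material 92.7%.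

The earlier runs and the new flask stem from a simulated flask on assumed constants, and the scatter is random.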